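The only stereocentre, C3, lies in ring C between two CH2 groups, C2 and C4. If both are tied to one carbonyl carbon, they become the enantiotopic α-carbons of a mirror-symmetric 3-(ring-B aryl)cyclobutanone. A catalytic asymmetric Baeyer–Villiger oxidation of that ketone puts the future O1 on C2, widens the four-membered ring to a butyrolactone and fixes C3 as R, all in one operation. C4 ends up beside a carboxyl carbon, which a decarboxylative arylation later swaps for C4a of ring A. Aryl ether formation O1–C8a then closes ring C. The precursor carries the complete ring B (4'-O-prenyl, 5'-(1,1-dimethylallyl)) with 2'-OH masked as TIPS ether.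

Key step: step 7

Assumption: the (R)-configured phosphoric acid is taken to induce the same spatial sense as with simpler 3-arylcyclobutanones, giving the (R)-lactone; should the ortho-silyloxyaryl group reverse the sense, the (S)-acid is used and nothing else changes.

Abbreviations:
- ArB = 5-(2-methylbut-3-en-2-yl)-4-[(3-methylbut-2-en-1-yl)oxy]-2-[(triisopropylsilyl)oxy]phenyl, the finished ring B attached through C1'.
- prenyl = 3-methylbut-2-en-1-yl.
- dtbbpy = 4,4'-di-tert-butyl-2,2'-bipyridine.
- DIC = diisopropylcarbodiimide.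

Remarks on the design:
- **Configuration.** C3 of the target is R. The ranking CH2–O > C1' (aryl) > CH2–C > H holds in every chiral compound below, so all of them are R, and no later step touches a bond at C3.
- **No ketal on the ketone.** The cyclobutanone carbonyl goes unprotected through the nickel coupling, because a magnesium-free arylzinc chloride does not add to ketones at room temperature. This saves the ketal steps and avoids an acidic deketalisation next to the acid-labile prenyl ether.
- **Why TIPS at O2'.** It steers the Claisen shift, resists O→C silyl migration in the ortho-metalated arene, and survives hydroxide, carbonate and mild acid.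
- **The γ-hydroxy acid.** It is never set free from the lactone, since it would close again.

Step 1
Reactants: 1 4-bromoresorcinol (4-bromobenzene-1,3-diol); 2 prenyl bromide (1-bromo-3-methylbut-2-ene)
Product: 3 2-bromo-5-(prenyloxy)phenol
Conditions: K2CO3 (1 equiv), 2 (1 equiv), acetone, 0 °C to rt
Reagents that add atoms: none
Why: Williamson ether synthesis with one equivalent of base and halide, in which the hydroxyl para to bromine is the less hindered one and gives the more nucleophilic phenoxide, while the ortho-bromo hydroxyl is shielded and inductively deactivated, so mono-alkylation should fall on the future O4' (isomer and bis-ether are removed by chromatography).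

Step 2
Reactants: 3 2-bromo-5-(prenyloxy)phenol
Product: 4 [2-bromo-5-(prenyloxy)phenoxy]triisopropylsilane
Conditions: TIPSCl, imidazole, DMF, rt
Reagents that add atoms: triisopropylsilyl chloride, CC(C)[Si](Cl)(C(C)C)C(C)C
Why: Imidazole-promoted silylation of a phenol, which places a very bulky group next to C3' before the sigmatropic step.

Step 3
Reactants: 4 [2-bromo-5-(prenyloxy)phenoxy]triisopropylsilane
Product: 6 4-bromo-2-(2-methylbut-3-en-2-yl)-5-[(triisopropylsilyl)oxy]phenol, via ortho-dienone 5 (not isolated)
Conditions: PhNEt2, 190–200 °C, Ar, sealed vessel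
Reagents that add atoms: none
Why: Aromatic Claisen rearrangement ([3,3] shift with allyl inversion, then tautomerisation of 5) turns the O-prenyl group into a C-bound 1,1-dimethylallyl group; of the two ortho positions C3' is walled off by the OTIPS group, so the shift should go to C5', and the basic solvent speeds enolisation and suppresses acid-induced cyclisation of the product.

Step 4
Reactants: 6 4-bromo-2-(2-methylbut-3-en-2-yl)-5-[(triisopropylsilyl)oxy]phenol; 2 prenyl bromide
Product: 7 ArB–Br (1-bromo-5-(2-methylbut-3-en-2-yl)-4-(prenyloxy)-2-[(triisopropylsilyl)oxy]benzene)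
Conditions: K2CO3, acetone, reflux
Reagents that add atoms: none
Why: Williamson ether synthesis on the only free phenol, under carbonate/acetone conditions that leave an aryl TIPS ether intact.

Step 5
Reactants: 8 3-oxocyclobutane-1-carboxylic acid
Product: 9 1,3-dioxoisoindolin-2-yl 3-oxocyclobutane-1-carboxylate
Conditions: N-hydroxyphthalimide, DIC, DMAP (cat.), CH2Cl2, rt
Reagents that add atoms: N-hydroxyphthalimide, O=C1c2ccccc2C(=O)N1O
Why: Carbodiimide (Steglich-type) esterification gives the redox-active N-acyloxyphthalimide without touching the ketone.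

Step 6
Reactants: 7 ArB–Br; 9 1,3-dioxoisoindolin-2-yl 3-oxocyclobutane-1-carboxylate
Product: 12 3-(ArB)cyclobutan-1-one, via aryllithium 10 (not isolated), via arylzinc chloride 11 (not isolated)
Conditions: 7, n-BuLi, THF, −78 °C; ZnCl2, −78 °C to rt; then 9 (limiting), NiCl2·glyme (20 mol %), dtbbpy (40 mol %), THF/DMF, rt
Reagents that add atoms: none
Why: Nickel-catalysed decarboxylative Negishi-type arylation of a secondary redox-active ester, in which aryl-nickel reduces 9 by single-electron transfer, CO2 and phthalimide anion leave and the 3-oxocyclobutyl radical is captured at nickel and coupled with the aryl group; Br/Li exchange and transmetalation are both finished at −78 °C so that the 1,3 O→C silyl shift (retro-Brook) of 10 cannot compete.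

Step 7
Reactants: 12 3-(ArB)cyclobutan-1-one
Product: 14 (R)-4-(ArB)dihydrofuran-2(3H)-one, via Criegee adduct 13 (not isolated)
Conditions: 30 % aq. H2O2 (1.5 equiv), (R)-3,3'-di(pyren-1-yl)-H8-BINOL hydrogen phosphate (10 mol %), CHCl3, −40 °C
Reagents that add atoms: hydrogen peroxide, OO
Why: The phosphoric acid binds ketone and H2O2 through hydrogen bonds, peroxide adds to the strained carbonyl to give Criegee adduct 13, and the ring methylene standing antiperiplanar to the O–O bond moves from carbon to oxygen as water departs. The closest known reaction type is the chiral-Brønsted-acid-catalysed asymmetric Baeyer–Villiger oxidation of prochiral 3-arylcyclobutanones with aqueous hydrogen peroxide. The γ-butyrolactone ring is not made by cyclisation but by a one-atom ring expansion (four to five members) through this 1,2-shift, which creates the O1–C2 and O1–C(=O) bonds. C3 becomes a stereocentre because its two formerly enantiotopic CH2 arms are now different, and the arm that migrates is selected by the chiral pocket holding the diastereomeric Criegee adducts, with the bulky ortho-silyloxyaryl group pushed away from the pyrenyl walls, so that the (R)-acid should give (R)-14. The step needs chemoselectivity for the carbonyl group over the trisubstituted and the terminal olefin, the electron-rich arene and the acid-labile prenyl ether. This is secured by ring strain, which lets plain H2O2 react at −40 °C with no peracid present, and by the weakness of the acid at that temperature.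

Step 8
Reactants: 14 (R)-4-(ArB)dihydrofuran-2(3H)-one
Product: 17 (R)-3-(ArB)-4-[(tert-butyldimethylsilyl)oxy]butanoic acid, via sodium hydroxy-carboxylate 15 (not isolated), via bis-TBS derivative 16 (not isolated)
Conditions: 1 M aq. NaOH (1.05 equiv), THF, rt, evaporate to dryness; TBSCl (3 equiv), imidazole, DMF, rt; K2CO3, MeOH/THF/H2O, rt; aq. KHSO4 to pH 4–5
Reagents that add atoms: sodium hydroxide, [Na+].[OH-]; tert-butyldimethylsilyl chloride, CC(C)(C)[Si](C)(C)Cl
Why: Lactone saponification, exhaustive silylation and selective hydrolysis of the labile silyl ester, run so that salt 15 is silylated without ever being protonated (the free γ-hydroxy acid would relactonise), while C3 is β to the carboxyl group and cannot epimerise.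

Step 9
Reactants: 17 (R)-3-(ArB)-4-[(tert-butyldimethylsilyl)oxy]butanoic acid
Product: 18 1,3-dioxoisoindolin-2-yl (R)-3-(ArB)-4-[(tert-butyldimethylsilyl)oxy]butanoate
Conditions: N-hydroxyphthalimide, DIC, DMAP (cat.), CH2Cl2, rt
Reagents that add atoms: N-hydroxyphthalimide, O=C1c2ccccc2C(=O)N1O
Why: Steglich-type esterification to the redox-active ester, possible only because the γ-oxygen is silylated and cannot attack the activated carboxyl group.

Step 10
Reactants: 19 4-bromo-3-chlorophenol
Product: 20 (4-bromo-3-chlorophenoxy)triisopropylsilane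
Conditions: TIPSCl, imidazole, DMF, rt
Reagents that add atoms: triisopropylsilyl chloride, CC(C)[Si](Cl)(C(C)C)C(C)C
Why: Standard phenol silylation, giving ring A with the future C4a as C–Br, C8a as C–Cl and O7 protected by the same group as O2'.

Step 11
Reactants: 20 (4-bromo-3-chlorophenoxy)triisopropylsilane; 18 1,3-dioxoisoindolin-2-yl (R)-3-(ArB)-4-[(tert-butyldimethylsilyl)oxy]butanoate
Product: 23 tert-butyl{(2R)-2-(ArB)-3-[2-chloro-4-(triisopropylsilyloxy)phenyl]propoxy}dimethylsilane, via aryllithium 21 (not isolated), via arylzinc chloride 22 (not isolated)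
Conditions: 20, n-BuLi, THF, −78 °C, 15 min; ZnCl2, −78 °C to rt; then 18 (limiting, 22 3 equiv), NiCl2·glyme (20 mol %), dtbbpy (40 mol %), THF/DMF, rt
Reagents that add atoms: none
Why: Nickel-catalysed decarboxylative Negishi-type arylation of a primary redox-active ester excises the former carbonyl carbon as CO2 and joins the C4 radical to C4a; the hindered C–Cl bond should be left alone by the bipyridine–nickel catalyst at room temperature, the radical centre is one carbon away from C3 so the configuration is untouched, and a 1,2-aryl shift of the β-aryl radical is far slower than capture by nickel.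

Step 12
Reactants: 23 tert-butyl{(2R)-2-(ArB)-3-[2-chloro-4-(triisopropylsilyloxy)phenyl]propoxy}dimethylsilane
Product: 24 (2R)-2-(ArB)-3-[2-chloro-4-(triisopropylsilyloxy)phenyl]propan-1-ol
Conditions: CSA (10 mol %), MeOH/CH2Cl2, 0 °C
Reagents that add atoms: none
Why: Acid-catalysed methanolysis discriminates between classes of silyl ether, a primary alkyl TBS ether being cleaved much faster than aryl TIPS ethers, and catalytic acid at 0 °C is too mild to ionise the aryl prenyl ether.

Step 13
Reactants: 24 (2R)-2-(ArB)-3-[2-chloro-4-(triisopropylsilyloxy)phenyl]propan-1-ol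
Product: 25 (3R)-3-(ArB)-7-[(triisopropylsilyl)oxy]chromane (2',7-bis-O-TIPS manuifolin D)
Conditions: Pd(OAc)2 (3 mol %), 2-(di-tert-butylphosphino)-1,1'-binaphthyl (4 mol %), Cs2CO3, toluene, 70 °C
Reagents that add atoms: none
Why: Intramolecular Buchwald–Hartwig-type C–O coupling (oxidative addition into C8a–Cl, alkoxide binding, reductive elimination to the six-membered ring), in which the bulky di-tert-butylbiaryl phosphine favours reductive elimination over β-hydride elimination of the primary alkoxide, so hindered a Pd(0) should ionise the trisubstituted prenyl ether of an electron-rich phenol much more slowly than it inserts into C–Cl, and TIPS resists transfer to the neighbouring alkoxide.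

Step 14
Reactants: 25 (3R)-3-(ArB)-7-[(triisopropylsilyl)oxy]chromane
Product: 26 manuifolin D, (3R)-3-[2-hydroxy-5-(2-methylbut-3-en-2-yl)-4-(prenyloxy)phenyl]chroman-7-ol
Conditions: TBAF/AcOH (1:1, 2.5 equiv), THF, 0 °C
Reagents that add atoms: none
Why: Fluoride-induced cleavage of both aryl silyl ethers, buffered by acetic acid, leaves the prenyl ether, the 1,1-dimethylallyl group and C3 untouched.

Compound list
1 | 4-bromoresorcinol | Oc1ccc(Br)c(O)c1 | starting material
2 | prenyl bromide | CC(C)=CCBr | starting material
3 | 2-bromo-5-(prenyloxy)phenol | Oc1cc(OCC=C(C)C)ccc1Br | intermediate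
4 | [2-bromo-5-(prenyloxy)phenoxy]triisopropylsilane | CC(C)=CCOc1ccc(Br)c(O[Si](C(C)C)(C(C)C)C(C)C)c1 | intermediate
5 | 4-bromo-6-(2-methylbut-3-en-2-yl)-3-[(triisopropylsilyl)oxy]cyclohexa-2,4-dien-1-one (racemic, transient) | C=CC(C)(C)C1C=C(Br)C(O[Si](C(C)C)(C(C)C)C(C)C)=CC1=O | intermediate (not isolated)
6 | 4-bromo-2-(2-methylbut-3-en-2-yl)-5-[(triisopropylsilyl)oxy]phenol | C=CC(C)(C)c1cc(Br)c(O[Si](C(C)C)(C(C)C)C(C)C)cc1O | intermediate
7 | ArB–Br | C=CC(C)(C)c1cc(Br)c(O[Si](C(C)C)(C(C)C)C(C)C)cc1OCC=C(C)C | intermediate
8 | 3-oxocyclobutane-1-carboxylic acid | O=C1CC(C(=O)O)C1 | starting material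
9 | 1,3-dioxoisoindolin-2-yl 3-oxocyclobutane-1-carboxylate | O=C1CC(C(=O)ON2C(=O)c3ccccc3C2=O)C1 | intermediate
10 | ArB–Li | C=CC(C)(C)c1cc([Li])c(O[Si](C(C)C)(C(C)C)C(C)C)cc1OCC=C(C)C | intermediate (not isolated)
11 | ArB–ZnCl | C=CC(C)(C)c1cc([Zn]Cl)c(O[Si](C(C)C)(C(C)C)C(C)C)cc1OCC=C(C)C | intermediate (not isolated)
12 | 3-(ArB)cyclobutan-1-one | C=CC(C)(C)c1cc(C2CC(=O)C2)c(O[Si](C(C)C)(C(C)C)C(C)C)cc1OCC=C(C)C | intermediate
13 | 3-(ArB)-1-hydroperoxycyclobutan-1-ol (Criegee adduct) | C=CC(C)(C)c1cc(C2CC(O)(OO)C2)c(O[Si](C(C)C)(C(C)C)C(C)C)cc1OCC=C(C)C | intermediate (not isolated)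
14 | (R)-4-(ArB)dihydrofuran-2(3H)-one | C=CC(C)(C)c1cc([C@@H]2COC(=O)C2)c(O[Si](C(C)C)(C(C)C)C(C)C)cc1OCC=C(C)C | intermediate
15 | sodium (R)-3-(ArB)-4-hydroxybutanoate | C=CC(C)(C)c1cc([C@@H](CC(=O)[O-])CO)c(O[Si](C(C)C)(C(C)C)C(C)C)cc1OCC=C(C)C.[Na+] | intermediate (not isolated)
16 | tert-butyldimethylsilyl (R)-3-(ArB)-4-[(tert-butyldimethylsilyl)oxy]butanoate | C=CC(C)(C)c1cc([C@@H](CC(=O)O[Si](C)(C)C(C)(C)C)CO[Si](C)(C)C(C)(C)C)c(O[Si](C(C)C)(C(C)C)C(C)C)cc1OCC=C(C)C | intermediate (not isolated)
17 | (R)-3-(ArB)-4-[(tert-butyldimethylsilyl)oxy]butanoic acid | C=CC(C)(C)c1cc([C@@H](CC(=O)O)CO[Si](C)(C)C(C)(C)C)c(O[Si](C(C)C)(C(C)C)C(C)C)cc1OCC=C(C)C | intermediate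
18 | 1,3-dioxoisoindolin-2-yl (R)-3-(ArB)-4-[(tert-butyldimethylsilyl)oxy]butanoate | C=CC(C)(C)c1cc([C@@H](CC(=O)ON2C(=O)c3ccccc3C2=O)CO[Si](C)(C)C(C)(C)C)c(O[Si](C(C)C)(C(C)C)C(C)C)cc1OCC=C(C)C | intermediate
19 | 4-bromo-3-chlorophenol | Oc1ccc(Br)c(Cl)c1 | starting material
20 | (4-bromo-3-chlorophenoxy)triisopropylsilane | CC(C)[Si](Oc1ccc(Br)c(Cl)c1)(C(C)C)C(C)C | intermediate
21 | [2-chloro-4-(triisopropylsilyloxy)phenyl]lithium | CC(C)[Si](Oc1ccc([Li])c(Cl)c1)(C(C)C)C(C)C | intermediate (not isolated)
22 | [2-chloro-4-(triisopropylsilyloxy)phenyl]zinc chloride | CC(C)[Si](Oc1ccc([Zn]Cl)c(Cl)c1)(C(C)C)C(C)C | intermediate (not isolated)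
23 | tert-butyl{(2R)-2-(ArB)-3-[2-chloro-4-(triisopropylsilyloxy)phenyl]propoxy}dimethylsilane | C=CC(C)(C)c1cc([C@@H](Cc2ccc(O[Si](C(C)C)(C(C)C)C(C)C)cc2Cl)CO[Si](C)(C)C(C)(C)C)c(O[Si](C(C)C)(C(C)C)C(C)C)cc1OCC=C(C)C | intermediate
24 | (2R)-2-(ArB)-3-[2-chloro-4-(triisopropylsilyloxy)phenyl]propan-1-ol | C=CC(C)(C)c1cc([C@@H](Cc2ccc(O[Si](C(C)C)(C(C)C)C(C)C)cc2Cl)CO)c(O[Si](C(C)C)(C(C)C)C(C)C)cc1OCC=C(C)C | intermediate
25 | (3R)-3-(ArB)-7-[(triisopropylsilyl)oxy]chromane | C=CC(C)(C)c1cc([C@@H]2COc3cc(O[Si](C(C)C)(C(C)C)C(C)C)ccc3C2)c(O[Si](C(C)C)(C(C)C)C(C)C)cc1OCC=C(C)C | intermediate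
26 | manuifolin D, (3R) | C=CC(C)(C)c1cc([C@@H]2COc3cc(O)ccc3C2)c(O)cc1OCC=C(C)C | target

Total step count: 14 (the telescoped sequence of step 8 counted as one).
Longest linear sequence: 12 (steps 1–4, 6–9, 11–14).

Steps most likely to fail

**1. Step 7.** The discrimination between the two enantiotopic methylene groups may be too weak, because the aryl group that differentiates them is remote from the carbonyl and unusually bulky. Peroxide addition may also become sluggish at low temperature.

The fallback sets out from bromide 7 and comes back at lactone 14. Br/Li exchange at −78 °C (aryllithium 10), quenching with triisopropyl borate and mild aqueous work-up would give ArB-boronic acid F1. A rhodium-catalysed asymmetric conjugate addition (Hayashi–Miyaura reaction) of F1 to furan-2(5H)-one would then form the C1'–C3 bond under ligand control and give the same (R)-lactone. The conditions would be Rh(acac)(C2H4)2/(R)-BINAP in dioxane/H2O, the ligand antipode being chosen by analogy with cyclic enones and enoates. Steps 5 and 6 then drop out.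

**2. Step 11.** Capture of the primary radical by a nickel centre bearing an ortho-chloroaryl ligand may be slow, so that reduction, dimerisation or acyl transfer from the active ester take over. Nickel may also begin to insert into the C–Cl or the allylic C–O bond.

The fallback sets out from redox-active ester 18 and comes back at 23. Irradiation (blue LED) of 18 with bis(catecholato)diboron in DMAc would give catechol boronate F2 by radical decarboxylative borylation. F2 is transesterified in the same flask with pinacol/Et3N to pinacol boronate F3. A B-alkyl Suzuki–Miyaura coupling of F3 with aryl bromide 20 (Pd(OAc)2/RuPhos, K2CO3, toluene/H2O, 80 °C) would take place at C–Br, which reacts well ahead of C–Cl. The C4–C4a bond is thus made in a two-electron palladium cycle, and 20 serves directly as the electrophile.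

**3. Step 6.** Three things may go wrong:
- O→C silyl migration in the aryllithium before transmetalation.
- Slow transmetalation or reductive elimination of the hindered ortho-silyloxyaryl group.
- Addition of the organometallic to the unprotected strained ketone.

The fallback reverses the polarity of the coupling. It sets out from acid 8 and bromide 7 and comes back at 12.
- Cristol–Firth–Hunsdiecker bromodecarboxylation of 8 (HgO, Br2, CH2Cl2, reflux) would give 3-bromocyclobutan-1-one F4.
- Ketalisation (HC(OMe)3, MeOH, cat. TsOH) would give 3-bromo-1,1-dimethoxycyclobutane F5.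
- Zinc insertion (Zn, LiCl, THF) would give (3,3-dimethoxycyclobutyl)zinc bromide F6.
- A palladium-catalysed Negishi coupling of F6 with 7 as the electrophile (Pd(OAc)2/CPhos, THF/toluene, rt) would give dimethyl ketal F7.
- PPTS in aqueous acetone would hydrolyse F7 to 12.

Further compounds
F1 | step 7 | ArB-boronic acid | C=CC(C)(C)c1cc(B(O)O)c(O[Si](C(C)C)(C(C)C)C(C)C)cc1OCC=C(C)C
F2 | step 11 | 2-{(2R)-2-(ArB)-3-[(tert-butyldimethylsilyl)oxy]propyl}-1,3,2-benzodioxaborole | C=CC(C)(C)c1cc([C@@H](CB2Oc3ccccc3O2)CO[Si](C)(C)C(C)(C)C)c(O[Si](C(C)C)(C(C)C)C(C)C)cc1OCC=C(C)C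
F3 | step 11 | 2-{(2R)-2-(ArB)-3-[(tert-butyldimethylsilyl)oxy]propyl}-4,4,5,5-tetramethyl-1,3,2-dioxaborolane | C=CC(C)(C)c1cc([C@@H](CB2OC(C)(C)C(C)(C)O2)CO[Si](C)(C)C(C)(C)C)c(O[Si](C(C)C)(C(C)C)C(C)C)cc1OCC=C(C)C
F4 | step 6 | 3-bromocyclobutan-1-one | O=C1CC(Br)C1
F5 | step 6 | 3-bromo-1,1-dimethoxycyclobutane | COC1(OC)CC(Br)C1
F6 | step 6 | (3,3-dimethoxycyclobutyl)zinc bromide | COC1(OC)CC([Zn]Br)C1
F7 | step 6 | 3-(ArB)-1,1-dimethoxycyclobutane | C=CC(C)(C)c1cc(C2CC(OC)(OC)C2)c(O[Si](C(C)C)(C(C)C)C(C)C)cc1OCC=C(C)C
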